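**Retrosynthetic overview**
1. Target ⇒ its ring A methyl ether (O-demethylation last). All three benzene rings are bought and none is built, so the only skeletal bonds to make are the two aryl C–O bonds.
2. A–O–B bond (key step) ⇒ ring A phenoxide + ring B as an aryl cation equivalent, i.e. a polarity-reversed aryl carbon. The reagent is an oxygen-bridged cyclic diaryliodonium salt spanning rings B and C, opened at the tribrominated ring so that the iodine stays behind as the iodide of ring C.
3. Cyclic iodonium salt ⇒ 2-iodo diaryl ether B–O–C, by oxidation at iodine and ring closure onto ring B.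
4. B–O–C bond ⇒ 4-bromo-2-iodophenoxide + ring B again as an aryl cation equivalent, a (2,3,4-tribromophenyl)(2,4,6-trimethoxyphenyl)iodonium salt. It comes from 1,2,3-tribromobenzene by C4 iodination, then oxidation and coupling with 1,3,5-trimethoxybenzene as the ligand that stays on iodine.
5. Ring order: the only ring formed is the temporary six-membered iodine/oxygen ring (step 4), which is opened again in step 5.

Assumption: the target has no stereocentre and no configurationally stable axis, so the achiral compound drawn is the single species to be made.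

**Step 1**
Reactants: 1 1,2,3-tribromobenzene
Product: 2 1,2,3-tribromo-4-iodobenzene
Conditions: NIS (1.05 equiv), TfOH, 0 °C → rt; recrystallise
Reagents that add atoms: N-iodosuccinimide, O=C1CCC(=O)N1I
Why: Electrophilic aromatic iodination of a deactivated arene by protonated N-iodosuccinimide, which goes to C4 (ortho to one bromine and para to another, the site 1,2,3-trihalobenzenes also choose in nitration), the minor 5-iodo isomer being removed by recrystallisation.

**Step 2**
Reactants: 2 1,2,3-tribromo-4-iodobenzene; 3 1,3,5-trimethoxybenzene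
Product: 5 (2,3,4-tribromophenyl)(2,4,6-trimethoxyphenyl)iodonium 4-methylbenzenesulfonate, via hydroxy(tosyloxy)iodane 4 (not isolated)
Conditions: mCPBA, TsOH·H2O, MeCN, 77 °C; then 3, 77 °C → rt; Et2O trituration, filter
Reagents that add atoms: 4-methylbenzenesulfonic acid, Cc1ccc(S(=O)(=O)O)cc1
Why: One-pot unsymmetrical diaryliodonium synthesis, in which the aryl iodide is oxidised to a Koser-type hydroxy(tosyloxy)iodane and the trivalent iodine then substitutes the very nucleophilic 1,3,5-trimethoxybenzene by electrophilic aromatic substitution.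

**Step 3**
Reactants: 5 (2,3,4-tribromophenyl)(2,4,6-trimethoxyphenyl)iodonium 4-methylbenzenesulfonate; 6 4-bromo-2-iodophenol
Product: 8 1,2,3-tribromo-4-(4-bromo-2-iodophenoxy)benzene, via potassium phenoxide 7 (not isolated)
Conditions: 6, t-BuOK (1.0 equiv), THF, 0 °C; then 5, 40 °C, dark
Reagents that add atoms: none
Why: Metal-free O-arylation of a phenoxide by a diaryliodonium salt (ligand exchange at iodine, then ligand coupling), in which the electron-rich trimethoxyphenyl group stays on iodine and only the electron-poor, ortho-substituted 2,3,4-tribromophenyl group is transferred, with no C–Br or C–I bond touched.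

**Step 4**
Reactants: 8 1,2,3-tribromo-4-(4-bromo-2-iodophenoxy)benzene
Product: 10 1,2,3,7-tetrabromodibenzo[b,e][1,4]iodaoxin-5-ium trifluoromethanesulfonate (I+ bridges C6 of the tribromophenoxy ring and C2 of the bromophenoxy ring; the ether oxygen is the other bridge), via hydroxy(triflyloxy)iodane 9 (not isolated)
Conditions: mCPBA, TfOH, CH2Cl2, 0 °C → rt (40 °C if slow); Et2O precipitation
Reagents that add atoms: trifluoromethanesulfonic acid, OS(=O)(=O)C(F)(F)F
Why: Oxidative cyclisation to a cyclic diaryliodonium triflate, in which the aryl iodide is oxidised to trivalent iodine and then attacks ring B by intramolecular electrophilic aromatic substitution ortho to the ether oxygen and para to a bromine, the only position the tether can reach.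

**Step 5**
Reactants: 10 1,2,3,7-tetrabromodibenzo[b,e][1,4]iodaoxin-5-ium trifluoromethanesulfonate; 11 2,4-dibromo-6-methoxyphenol
Product: 13 1,2,3-tribromo-4-(4-bromo-2-iodophenoxy)-5-(2,4-dibromo-6-methoxyphenoxy)benzene, via potassium phenoxide 12 (not isolated)
Conditions: 11, t-BuOK (1.0 equiv), DMF, 0 °C; then 10, 60 → 80 °C, no metal catalyst, dark
Reagents that add atoms: none
Why: Proposed new method: metal-free ring-opening O-arylation, in which the phenoxide exchanges onto iodine and ligand-couples (SNAr-like) at the iodine-bound carbon of the more electron-poor ring B (bromines para and twice meta) rather than ring C (one meta bromine), so the aryloxy group lands on ring B and the iodine stays ortho to the ether oxygen of ring C, while the exactly stoichiometric base leaves no strong base to trigger an aryne pathway; the closest known reactions are the metal-free O-arylation of hindered phenoxides by acyclic diaryliodonium salts, which transfers the more electron-poor aryl group, and the ring opening of cyclic diaryliodonium salts by heteroatom nucleophiles.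

**Step 6**
Reactants: 13 1,2,3-tribromo-4-(4-bromo-2-iodophenoxy)-5-(2,4-dibromo-6-methoxyphenoxy)benzene
Product: 15 bromoiesol B (3,5-dibromo-2-[3,4,5-tribromo-2-(4-bromo-2-iodophenoxy)phenoxy]phenol), via aryloxydibromoborane 14 (not isolated)
Conditions: BBr3, CH2Cl2, −78 → 0 °C; then H2O
Reagents that add atoms: none
Why: Lewis-acid O-demethylation of an aryl methyl ether (bromide attacks the methyl group of the boron-complexed ether), which leaves the diaryl ethers, the six aryl bromides and the aryl iodide intact.

**Compound list**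
1 | 1,2,3-tribromobenzene | Brc1cccc(Br)c1Br | starting material
2 | 1,2,3-tribromo-4-iodobenzene | Ic1ccc(Br)c(Br)c1Br | intermediate
3 | 1,3,5-trimethoxybenzene | COc1cc(OC)cc(OC)c1 | starting material
4 | 1,2,3-tribromo-4-[hydroxy(tosyloxy)-lambda-3-iodanyl]benzene | Cc1ccc(cc1)S(=O)(=O)OI(O)c1ccc(Br)c(Br)c1Br | intermediate (not isolated)
5 | (2,3,4-tribromophenyl)(2,4,6-trimethoxyphenyl)iodonium 4-methylbenzenesulfonate | COc1cc(OC)c([I+]c2ccc(Br)c(Br)c2Br)c(OC)c1.Cc1ccc(S(=O)(=O)[O-])cc1 | intermediate
6 | 4-bromo-2-iodophenol | Oc1ccc(Br)cc1I | starting material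
7 | potassium 4-bromo-2-iodophenolate | [K+].[O-]c1ccc(Br)cc1I | intermediate (not isolated)
8 | 1,2,3-tribromo-4-(4-bromo-2-iodophenoxy)benzene | Brc1ccc(Oc2ccc(Br)c(Br)c2Br)c(I)c1 | intermediate
9 | [5-bromo-2-(2,3,4-tribromophenoxy)phenyl](hydroxy)-lambda-3-iodanyl trifluoromethanesulfonate | OI(OS(=O)(=O)C(F)(F)F)c1cc(Br)ccc1Oc1ccc(Br)c(Br)c1Br | intermediate (not isolated)
10 | 1,2,3,7-tetrabromodibenzo[b,e][1,4]iodaoxin-5-ium trifluoromethanesulfonate | [O-]S(=O)(=O)C(F)(F)F.Brc1ccc2Oc3c(Br)c(Br)c(Br)cc3[I+]c2c1 | intermediate
11 | 2,4-dibromo-6-methoxyphenol | COc1cc(Br)cc(Br)c1O | starting material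
12 | potassium 2,4-dibromo-6-methoxyphenolate | [K+].COc1cc(Br)cc(Br)c1[O-] | intermediate (not isolated)
13 | 1,2,3-tribromo-4-(4-bromo-2-iodophenoxy)-5-(2,4-dibromo-6-methoxyphenoxy)benzene | COc1cc(Br)cc(Br)c1Oc1cc(Br)c(Br)c(Br)c1Oc1ccc(Br)cc1I | intermediate
14 | dibromo{3,5-dibromo-2-[3,4,5-tribromo-2-(4-bromo-2-iodophenoxy)phenoxy]phenoxy}borane | BrB(Br)Oc1cc(Br)cc(Br)c1Oc1cc(Br)c(Br)c(Br)c1Oc1ccc(Br)cc1I | intermediate (not isolated)
15 | bromoiesol B, 3,5-dibromo-2-[3,4,5-tribromo-2-(4-bromo-2-iodophenoxy)phenoxy]phenol | Oc1cc(Br)cc(Br)c1Oc1cc(Br)c(Br)c(Br)c1Oc1ccc(Br)cc1I | target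

**Totals**
Total step count: 6. Longest linear sequence: 6 steps (1 → 2 → 5 → 8 → 10 → 13 → 15).

**Three steps most likely to fail**

Step 5 (ring opening of 10). The 2,6-disubstituted, weakly nucleophilic phenoxide 12 may open the cyclic salt slowly, so that decomposition or attack at the ring C carbon competes. The fallback sets out from 10 and reverses the roles of rings A and B. Salt 10 is opened with the small nucleophile hydroxide (NaOH, H2O/1,4-dioxane, 80 °C) to 3,4,5-tribromo-2-(4-bromo-2-iodophenoxy)phenol F1. Its phenoxide then displaces fluoride from commercial 3,5-dibromo-2-fluorobenzaldehyde (K2CO3, DMF, 70 °C; SNAr activated by the ortho formyl group) to give 3,5-dibromo-2-[3,4,5-tribromo-2-(4-bromo-2-iodophenoxy)phenoxy]benzaldehyde F2. Baeyer–Villiger (Dakin-type) oxidation with buffered mCPBA in CH2Cl2 gives 3,5-dibromo-2-[3,4,5-tribromo-2-(4-bromo-2-iodophenoxy)phenoxy]phenyl formate F3, and K2CO3/MeOH cleaves it. The fallback returns to the route at 15, so 13 and step 6 are bypassed.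

Step 4 (cyclisation onto the tribrominated ring). Ring B carries three bromines and may be too deactivated for the intramolecular substitution. The fallback sets out from 5 and puts the iodine on ring B, so that the ring closure attacks the far more nucleophilic ring C. Salt 5 is hydrolysed (aq NaOH, 1,4-dioxane, 80 °C) to 2,3,4-tribromophenol F4, the trimethoxyphenyl group again staying on iodine. Iodination ortho to the hydroxyl group, the para position being blocked (N-iodosuccinimide, cat. TsOH, MeCN), gives 2,3,4-tribromo-6-iodophenol F5. O-arylation with commercial bis(4-bromophenyl)iodonium triflate (t-BuOK, THF, 40 °C) gives 1,2,3-tribromo-4-(4-bromophenoxy)-5-iodobenzene F6. Oxidation with mCPBA/TfOH in CH2Cl2 then closes the ring ortho to the oxygen of the 4-bromophenoxy ring. The fallback returns to the route at 10.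

Step 1 (electrophilic iodination of 1). The C4/C5 selectivity may be poor, or the isomers may not separate. The fallback sets out from 1 and fixes the site by C–H acidity instead of by electrophilic substitution. Only the C4 hydrogen is ortho to a bromine, so deprotonation with TMPMgCl·LiCl in THF at −40 °C gives (2,3,4-tribromophenyl)magnesium chloride F7. The magnesium base and the low temperature hold back halogen migration and aryne formation. Quenching with I2 at −40 °C gives the aryl iodide. The fallback returns to the route at 2.

**Further compounds**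
F1 | step 5 | 3,4,5-tribromo-2-(4-bromo-2-iodophenoxy)phenol | Oc1cc(Br)c(Br)c(Br)c1Oc1ccc(Br)cc1I
F2 | step 5 | 3,5-dibromo-2-[3,4,5-tribromo-2-(4-bromo-2-iodophenoxy)phenoxy]benzaldehyde | O=Cc1cc(Br)cc(Br)c1Oc1cc(Br)c(Br)c(Br)c1Oc1ccc(Br)cc1I
F3 | step 5 | 3,5-dibromo-2-[3,4,5-tribromo-2-(4-bromo-2-iodophenoxy)phenoxy]phenyl formate | O=COc1cc(Br)cc(Br)c1Oc1cc(Br)c(Br)c(Br)c1Oc1ccc(Br)cc1I
F4 | step 4 | 2,3,4-tribromophenol | Oc1ccc(Br)c(Br)c1Br
F5 | step 4 | 2,3,4-tribromo-6-iodophenol | Oc1c(I)cc(Br)c(Br)c1Br
F6 | step 4 | 1,2,3-tribromo-4-(4-bromophenoxy)-5-iodobenzene | Brc1ccc(Oc2c(I)cc(Br)c(Br)c2Br)cc1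
F7 | step 1 | (2,3,4-tribromophenyl)magnesium chloride | Cl[Mg]c1ccc(Br)c(Br)c1Br
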